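**Strategy.** Everything rests on cutting ring A (C1, C10, C11, C12, C13, C14) across C1–C14 and C10–C11: a catalytic enantioselective Diels–Alder reaction joins ethyl (E)-3-methyl-4-oxobut-2-enoate (C2, C1, C15, C10, C9) with (1E,3E)-penta-1,3-dienyl acetate (C14–C11, C20). In one operation it builds the quaternary C1 and the trans C1-methyl/H-10 ring fusion, encoded in the E-alkene. Elimination to the 11,13-diene and α-face dihydroxylation then give the 11,12-diol and the 13,14-ene. The C2 and C9 carbonyls carry the two arms; a Nozaki–Hiyama–Kishi reaction closes the ten-membered ring at C6–C7 and a Reformatsky closure builds the lactone.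

Key step: step 2

Remark on the chemistry: briarane locants (C1–C20) are used for all intermediates and α is the face of ring A opposite the C15 methyl. The absolute sense of the catalyst in step 2 and of the borane in step 14 is taken from the accepted transition-state models for these reagent classes and would be confirmed on the first adduct.

Step 1
Reactants: 1 (E)-pent-2-enal
Product: 2 (1E,3E)-penta-1,3-dien-1-yl acetate
Conditions: t-BuOK, THF, −78 °C; then AcCl, −78 °C
Reagents that add atoms: acetyl chloride CC(=O)Cl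
Why: γ-Deprotonation should give the extended potassium dienolate, which is O-acetylated at low temperature to the 1E dienyl acetate (dienolate O-acylation); any 3Z isomer cannot reach the s-cis form and stays inert in step 2.

Step 2
Reactants: 2 (1E,3E)-penta-1,3-dien-1-yl acetate; 3 ethyl (E)-3-methyl-4-oxobut-2-enoate
Product: 4 ethyl 5-acetoxy-6-formyl-2,6-dimethylcyclohex-3-ene-1-carboxylate (ester and C15 methyl β; formyl, acetoxy and C20 methyl α)
Conditions: B-(o-tolyl)oxazaborolidine of (R)-α,α-diphenylprolinol·HNTf2 (20 mol%), CH2Cl2, −78 to −40 °C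
Reagents that add atoms: none
Why: The oxazaborolidinium ion binds the formyl oxygen of 3 and lowers its LUMO, so that a concerted, asynchronous, normal-demand [4+2] cycloaddition with the electron-rich diene 2 should overcome the steric cost of the trisubstituted alkene; the closest known reaction type is the chiral-Lewis-acid-catalysed Diels–Alder reaction of α-substituted enals that creates quaternary stereocentres. Ring A is closed in the intermolecular [4+2] mode, suprafacially on both partners, C14 bonding to C1 and C11 to C10. C1 and C10 are set in one event: their relative configuration (C15 methyl cis to C9, the later trans ring fusion) copies the E geometry of 3, and their absolute configuration comes from the catalyst, which should shield one face of the s-trans enal so that the diene adds to the Si face of C1 (the catalyst antipode would be taken if the first adduct showed the opposite sense). C11 and C14 arise cis to each other from the E,E-diene (endo formyl), which is all that step 3 needs, since both centres are erased there. The step needs regiocontrol, and the substrate secures it twice: the acetoxy terminus C14 bonds to the formyl-bearing C1 and the methyl terminus C11 to the ester-bearing C10, the "ortho" orientation for both donor–acceptor pairs. Activation of the aldehyde and not the ester follows from the higher Lewis basicity of the formyl group.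

Step 3
Reactants: 4 Diels–Alder adduct
Product: 5 ethyl (1S,6S)-6-formyl-2,6-dimethylcyclohexa-2,4-diene-1-carboxylate
Conditions: Pd(PPh3)4 (5 mol%), Et3N, THF, 65 °C
Reagents that add atoms: none
Why: Zerovalent palladium should ionise the allylic acetate with inversion to a π-allyl complex (C12–C14) whose only β-hydrogen, H-11, is syn to the metal because methyl and acetoxy were cis in 4, so β-hydride elimination gives the C11=C12/C13=C14 diene (palladium-catalysed 1,4-elimination of an allylic acetate).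

Step 4
Reactants: 5 diene aldehyde
Product: 6 ethyl (1S,6S)-6-[1-hydroxy-2-(methoxymethoxy)ethyl]-2,6-dimethylcyclohexa-2,4-diene-1-carboxylate (C2 epimers)
Conditions: Bu3SnCH2OCH2OCH3, n-BuLi, THF, −78 °C; then 5, −78 °C; H2O
Reagents that add atoms: tributyl[(methoxymethoxy)methyl]stannane CCCC[Sn](CCCC)(CCCC)COCOC
Why: The α-alkoxy organolithium from tin–lithium exchange should add to the non-enolisable neopentyl aldehyde faster than to the ester at −78 °C; the C2 carbinol mixture is removed in step 5.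

Step 5
Reactants: 6 carbinol
Product: 7 ethyl (1S,6S)-6-[(methoxymethoxy)acetyl]-2,6-dimethylcyclohexa-2,4-diene-1-carboxylate
Conditions: Dess–Martin periodinane, CH2Cl2, 0 °C to rt
Reagents that add atoms: none
Why: Dess–Martin oxidation of the secondary alcohol should give the α-alkoxy ketone, which can enolise only toward C3 because C1 is quaternary.

Step 6
Reactants: 7 diene ketone
Product: 8 ethyl 2,3-dihydroxy-6-[(methoxymethoxy)acetyl]-2,6-dimethylcyclohex-4-ene-1-carboxylate (11α,12α-diol)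
Conditions: OsO4 (2 mol%), NMO (1.05 equiv), acetone/H2O, 0 °C
Reagents that add atoms: N-methylmorpholine N-oxide C[N+]1([O-])CCOCC1 (oxygen source through catalytic osmium tetroxide O=[Os](=O)(=O)=O)
Why: Catalytic syn-dihydroxylation should attack the more electron-rich trisubstituted C11=C12 bond from the α face, anti to the C9 ester on the neighbouring C10 and to the C15 methyl, setting C11 and C12 as the cis-diol while the hindered, acyl-deactivated C13=C14 bond remains.

Step 7
Reactants: 8 diol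
Product: 9 11,12-O-isopropylidene derivative of 8
Conditions: Me2C(OMe)2, PPTS (cat.), CH2Cl2, rt
Reagents that add atoms: 2,2-dimethoxypropane COC(C)(C)OC
Why: Acid-catalysed transketalisation should close the five-membered acetonide on the cis-diol and mask both hydroxyls until the last step.

Step 8
Reactants: 10 prop-2-yn-1-ol
Product: 12 (Z)-3-iodo-2-methylprop-2-en-1-ol, via alkenylmagnesium alkoxide 11 (not isolated)
Conditions: MeMgBr (2.2 equiv), CuI (10 mol%), THF, −10 °C to rt; then I2, −78 to 0 °C; 1 M HCl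
Reagents that add atoms: methylmagnesium bromide C[Mg]Br; iodine II
Why: Copper-catalysed anti-carbomagnesiation of the magnesium alkoxide should place methyl on C5 and magnesium on C6 cis to the CH2O group through a five-membered chelate, and iodinolysis with retention gives the Z iodide.

Step 9
Reactants: 12 (Z)-3-iodo-2-methylprop-2-en-1-ol
Product: 13 (Z)-3-iodo-2-methylprop-2-enal
Conditions: MnO2, CH2Cl2, rt
Reagents that add atoms: none
Why: MnO2 should oxidise the allylic alcohol to the enal without touching the vinyl iodide or the alkene geometry.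

Step 10
Reactants: 9 ring A keto ester acetonide; 13 (Z)-3-iodo-2-methylprop-2-enal
Product: 15 syn-aldol ketone (C2=O; 3-OMOM; 4-OH; Z-C5=C6–I), via dibutylboron enolate 14 (not isolated)
Conditions: 9, Bu2BOTf, i-Pr2NEt, CH2Cl2, −78 to 0 °C; then 13, −78 °C; pH 7 buffer, H2O2, MeOH, 0 °C
Reagents that add atoms: none
Why: The Z(O)-boron enolate of the α-alkoxy ketone should react through a closed chair (Zimmerman–Traxler) transition state to the 3,4-syn aldol, the aldehyde approaching the enolate face away from the C10 branch of the quaternary C1 (C14 in the enolate plane, methyl toward boron), which sets C3 and C4.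

Step 11
Reactants: 15 aldol ketone
Product: 16 2,4-anti diol (2-OH, 3-OMOM, 4-OH)
Conditions: Me4NBH(OAc)3, MeCN/AcOH, −30 °C
Reagents that add atoms: none
Why: In this Evans–Saksena reduction the C4 alkoxy-triacetoxyborohydride should deliver hydride intramolecularly through a chair, giving the 2,4-anti diol and hence the 2,3-anti/3,4-syn array (C2 set).

Step 12
Reactants: 16 diol
Product: 17 2,4-bis-O-TBS ether ethyl ester
Conditions: TBSOTf, 2,6-lutidine, CH2Cl2, −78 to 0 °C
Reagents that add atoms: tert-butyldimethylsilyl triflate CC(C)(C)[Si](C)(C)OS(=O)(=O)C(F)(F)F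
Why: The silyl triflate should silylate both secondary hydroxyls, the neopentyl C2–OH included.

Step 13
Reactants: 17 ethyl ester
Product: 18 C9 aldehyde
Conditions: i-Bu2AlH (1.2 equiv), CH2Cl2, −78 °C; H2O, KNaC4H4O6 aq.
Reagents that add atoms: none
Why: At −78 °C the aluminium hemiacetal of the hindered ester should survive until work-up, so one hydride equivalent stops at the aldehyde.

Step 14
Reactants: 18 C9 aldehyde
Product: 19 8,9-syn adduct (9-OH, 8-O-(4-methoxyphenyl), C7 vinyl)
Conditions: allyl 4-methoxyphenyl ether, s-BuLi, THF, −78 °C; (+)-Ipc2BOMe; BF3·OEt2; then 18, −78 °C; NaOH, H2O2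
Reagents that add atoms: allyl 4-methoxyphenyl ether C=CCOc1ccc(OC)cc1
Why: Allylboration through a closed chair should give the 8,9-syn adduct from the Z-γ-aryloxyallyl borane, the isopinocampheyl ligands selecting the aldehyde face that sets C9 as in the target (reagent control); C8 is temporary.

Step 15
Reactants: 19 homoallylic alcohol
Product: 20 9-O-TBS ether
Conditions: TBSOTf, 2,6-lutidine, CH2Cl2, 0 °C
Reagents that add atoms: tert-butyldimethylsilyl triflate CC(C)(C)[Si](C)(C)OS(=O)(=O)C(F)(F)F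
Why: Silylation of the only free hydroxyl should protect C9–OH in the same class as C2–OH and C4–OH.

Step 16
Reactants: 20 terminal alkene
Product: 22 C7 aldehyde, via terminal diol 21 (not isolated)
Conditions: OsO4 (2 mol%), NaIO4, 2,6-lutidine, dioxane/H2O, rt
Reagents that add atoms: sodium periodate [Na+].[O-]I(=O)(=O)=O (oxygen source through catalytic osmium tetroxide O=[Os](=O)(=O)=O)
Why: In this Johnson–Lemieux oxidation OsO4 should dihydroxylate the unhindered monosubstituted alkene in preference to the hindered ring alkene and the iodo-substituted alkene, and periodate cleaves the diol to the aldehyde.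

Step 17
Reactants: 22 iodo aldehyde
Product: 23 ten-membered allylic alcohol (7-OH, Z-C5=C6)
Conditions: CrCl2 (10 equiv), NiCl2 (2 mol%), DMSO, rt, 0.003 M, slow addition of 22
Reagents that add atoms: none
Why: In the Nozaki–Hiyama–Kishi reaction nickel-catalysed insertion into the C–I bond and transmetalation to chromium should give an alkenylchromium species that adds only to the aldehyde under high dilution with retention of the Z geometry; Felkin–Anh addition anti to the C8 aryloxy group should set C7 (7,8-anti, hence 7,9-anti).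

Step 18
Reactants: 23 allylic alcohol
Product: 24 C7 2-bromopropanoate
Conditions: CH3CHBrCOBr, pyridine, CH2Cl2, 0 °C
Reagents that add atoms: 2-bromopropanoyl bromide CC(Br)C(=O)Br
Why: Acylation of the only free hydroxyl should install the three lactone carbons C19, C17 and C18 as a latent ester enolate.

Step 19
Reactants: 24 aryl ether
Product: 25 C8 alcohol
Conditions: (NH4)2Ce(NO3)6, pyridine, MeCN/H2O, 0 °C
Reagents that add atoms: none
Why: The tetravalent cerium salt should oxidise the electron-rich aryl ether to the quinone and release the C8 hydroxyl, while silyl ethers, acetals, the bromo ester and the alkenes are not oxidised under buffered conditions.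

Step 20
Reactants: 25 C8 alcohol
Product: 26 C8 ketone
Conditions: Dess–Martin periodinane, CH2Cl2, rt
Reagents that add atoms: none
Why: Dess–Martin oxidation under non-basic conditions should give the ketone without acyl migration or epimerisation at C7 and C9.

Step 21
Reactants: 26 bromo ester ketone
Product: 28 β-hydroxy lactone (8-OH; C17 H/CH3 epimers), via samarium enolate 27 (not isolated)
Conditions: SmI2 (2.5 equiv), THF, −78 °C; H2O
Reagents that add atoms: none
Why: SmI2 should reduce only the C–Br bond to an ester enolate (no base, so C7 and C9 are not epimerised) that adds to the C8 ketone in a five-membered Reformatsky closure; the ten-membered ring favours the transition state with C6 and C9 anti about C7–C8, which sets C8 in the trans-fused lactone.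

Step 22
Reactants: 28 β-hydroxy lactone
Product: 30 8,17-dihydroxy lactone, via dilithium dianion 29 (not isolated)
Conditions: LiN(i-Pr)2 (3 equiv), THF, −78 °C; 2-(phenylsulfonyl)-3-phenyloxaziridine, −78 °C; AcOH
Reagents that add atoms: 2-(phenylsulfonyl)-3-phenyloxaziridine O=S(=O)(c1ccccc1)N1OC1c1ccccc1
Why: The alkoxide/enolate dianion should be hydroxylated on the face anti to the C8 oxido group, as in alkylations of β-hydroxy lactone dianions, which sets C17 with OH trans to the C8–OH and methyl cis to it.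

Step 23
Reactants: 30 tris-TBS ether
Product: 31 2,4,9-triol
Conditions: Bu4NF, AcOH, THF, rt to 40 °C
Reagents that add atoms: none
Why: Buffered fluoride should cleave the three silyl ethers while the MOM ether, the acetonide and the lactone are inert.

Step 24
Reactants: 31 triol
Product: 32 2,4,9-triacetate
Conditions: Ac2O, pyridine, DMAP (cat.), CH2Cl2, 0 °C to rt
Reagents that add atoms: acetic anhydride CC(=O)OC(C)=O
Why: The three secondary hydroxyls should be acetylated well before the tertiary C8 and C17 hydroxyls react.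

Step 25
Reactants: 32 triacetate
Product: 33 target
Conditions: Me2BBr, CH2Cl2, −78 °C; NaHCO3 aq.
Reagents that add atoms: none
Why: The bromoborane should cleave the MOM ether and the acetonide through their oxocarbenium ions at −78 °C, where acetates and the lactone are inert and acyl migration to C3–OH is slow.

**Compound list**

1 | (E)-pent-2-enal | CC/C=C/C=O | starting material
2 | (1E,3E)-penta-1,3-dien-1-yl acetate | CC(=O)O/C=C/C=C/C | intermediate
3 | ethyl (E)-3-methyl-4-oxobut-2-enoate | CCOC(=O)/C=C(\C)C=O | starting material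
4 | ethyl 5-acetoxy-6-formyl-2,6-dimethylcyclohex-3-ene-1-carboxylate (ester and 6-methyl on one face; formyl, acetoxy and 2-methyl on the other) | O=C[C@@]1(C)[C@@H](OC(C)=O)C=C[C@@H](C)[C@@H]1C(=O)OCC | intermediate
5 | ethyl (1S,6S)-6-formyl-2,6-dimethylcyclohexa-2,4-diene-1-carboxylate | O=C[C@@]1(C)C=CC=C(C)[C@@H]1C(=O)OCC | intermediate
6 | ethyl (1S,6S)-6-[1-hydroxy-2-(methoxymethoxy)ethyl]-2,6-dimethylcyclohexa-2,4-diene-1-carboxylate (carbinol epimers) | COCOCC(O)[C@@]1(C)C=CC=C(C)[C@@H]1C(=O)OCC | intermediate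
7 | ethyl (1S,6S)-6-[(methoxymethoxy)acetyl]-2,6-dimethylcyclohexa-2,4-diene-1-carboxylate | COCOCC(=O)[C@@]1(C)C=CC=C(C)[C@@H]1C(=O)OCC | intermediate
8 | ethyl 2,3-dihydroxy-6-[(methoxymethoxy)acetyl]-2,6-dimethylcyclohex-4-ene-1-carboxylate (11α,12α-cis-diol, anti to the ester and the C15 methyl) | COCOCC(=O)[C@@]1(C)C=C[C@@H](O)[C@@](C)(O)[C@@H]1C(=O)OCC | intermediate
9 | 11,12-O-isopropylidene acetal of 8 | COCOCC(=O)[C@@]1(C)C=C[C@H]2OC(C)(C)O[C@@]2(C)[C@@H]1C(=O)OCC | intermediate
10 | prop-2-yn-1-ol | C#CCO | starting material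
11 | bromomagnesium (Z)-3-(bromomagnesio)-2-methylprop-2-en-1-olate | C/C(CO[Mg]Br)=C/[Mg]Br | intermediate
12 | (Z)-3-iodo-2-methylprop-2-en-1-ol | OC/C(C)=C\I | intermediate
13 | (Z)-3-iodo-2-methylprop-2-enal | O=C/C(C)=C\I | intermediate
14 | dibutylboron Z(O)-enolate of 9 | CCCCB(CCCC)O/C(=C\OCOC)[C@@]1(C)C=C[C@H]2OC(C)(C)O[C@@]2(C)[C@@H]1C(=O)OCC | intermediate
15 | aldol adduct: C2 ketone, 3-OMOM and 4-OH syn (configured as C3 and C4 of the target), Z-C5(CH3)=C6H–I, ring A acetonide ethyl ester | O=C([C@H](OCOC)[C@@H](O)/C(C)=C\I)[C@@]1(C)C=C[C@H]2OC(C)(C)O[C@@]2(C)[C@@H]1C(=O)OCC | intermediate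
16 | 2,4-diol: 2-OH anti to 3-OMOM and to 4-OH (C2–C4 as in the target) | O[C@H]([C@H](OCOC)[C@@H](O)/C(C)=C\I)[C@@]1(C)C=C[C@H]2OC(C)(C)O[C@@]2(C)[C@@H]1C(=O)OCC | intermediate
17 | 2,4-bis-O-TBS ether of 16 | CC(C)(C)[Si](C)(C)O[C@H]([C@H](OCOC)[C@@H](O[Si](C)(C)C(C)(C)C)/C(C)=C\I)[C@@]1(C)C=C[C@H]2OC(C)(C)O[C@@]2(C)[C@@H]1C(=O)OCC | intermediate
18 | C9 aldehyde from 17 | CC(C)(C)[Si](C)(C)O[C@H]([C@H](OCOC)[C@@H](O[Si](C)(C)C(C)(C)C)/C(C)=C\I)[C@@]1(C)C=C[C@H]2OC(C)(C)O[C@@]2(C)[C@@H]1C=O | intermediate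
19 | homoallylic alcohol: 9-OH (as in the target), 8-O-(4-methoxyphenyl) syn to it, C7 vinyl | CC(C)(C)[Si](C)(C)O[C@H]([C@H](OCOC)[C@@H](O[Si](C)(C)C(C)(C)C)/C(C)=C\I)[C@@]1(C)C=C[C@H]2OC(C)(C)O[C@@]2(C)[C@@H]1[C@H](O)[C@@H](Oc3ccc(OC)cc3)C=C | intermediate
20 | 9-O-TBS ether of 19 | CC(C)(C)[Si](C)(C)O[C@H]([C@H](OCOC)[C@@H](O[Si](C)(C)C(C)(C)C)/C(C)=C\I)[C@@]1(C)C=C[C@H]2OC(C)(C)O[C@@]2(C)[C@@H]1[C@H](O[Si](C)(C)C(C)(C)C)[C@@H](Oc3ccc(OC)cc3)C=C | intermediate
21 | terminal 1,2-diol from 20 | CC(C)(C)[Si](C)(C)O[C@H]([C@H](OCOC)[C@@H](O[Si](C)(C)C(C)(C)C)/C(C)=C\I)[C@@]1(C)C=C[C@H]2OC(C)(C)O[C@@]2(C)[C@@H]1[C@H](O[Si](C)(C)C(C)(C)C)[C@@H](Oc3ccc(OC)cc3)C(O)CO | intermediate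
22 | C7 aldehyde (8-O-aryl, 9-O-TBS) with the Z-vinyl iodide arm | CC(C)(C)[Si](C)(C)O[C@H]([C@H](OCOC)[C@@H](O[Si](C)(C)C(C)(C)C)/C(C)=C\I)[C@@]1(C)C=C[C@H]2OC(C)(C)O[C@@]2(C)[C@@H]1[C@H](O[Si](C)(C)C(C)(C)C)[C@@H](Oc3ccc(OC)cc3)C=O | intermediate
23 | ten-membered carbocycle: 2,4,9-tri-O-TBS, 3-O-MOM, Z-C5=C6, 7-OH (as in the target), 8-O-(4-methoxyphenyl), 11,12-acetonide, 13-ene | CC(C)(C)[Si](C)(C)O[C@@H]1[C@H](OCOC)[C@@H](O[Si](C)(C)C(C)(C)C)/C(C)=C\[C@H](O)[C@H](Oc3ccc(OC)cc3)[C@@H](O[Si](C)(C)C(C)(C)C)[C@H]2[C@]4(C)OC(C)(C)O[C@@H]4C=C[C@]12C | intermediate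
24 | 7-O-(2-bromopropanoyl) ester of 23 (bromide epimers) | CC(C)(C)[Si](C)(C)O[C@@H]1[C@H](OCOC)[C@@H](O[Si](C)(C)C(C)(C)C)/C(C)=C\[C@H](OC(=O)C(C)Br)[C@H](Oc3ccc(OC)cc3)[C@@H](O[Si](C)(C)C(C)(C)C)[C@H]2[C@]4(C)OC(C)(C)O[C@@H]4C=C[C@]12C | intermediate
25 | C8 alcohol from 24 | CC(C)(C)[Si](C)(C)O[C@@H]1[C@H](OCOC)[C@@H](O[Si](C)(C)C(C)(C)C)/C(C)=C\[C@H](OC(=O)C(C)Br)[C@H](O)[C@@H](O[Si](C)(C)C(C)(C)C)[C@H]2[C@]4(C)OC(C)(C)O[C@@H]4C=C[C@]12C | intermediate
26 | C8 ketone from 25 | CC(C)(C)[Si](C)(C)O[C@@H]1[C@H](OCOC)[C@@H](O[Si](C)(C)C(C)(C)C)/C(C)=C\[C@H](OC(=O)C(C)Br)C(=O)[C@@H](O[Si](C)(C)C(C)(C)C)[C@H]2[C@]4(C)OC(C)(C)O[C@@H]4C=C[C@]12C | intermediate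
27 | samarium ester enolate of 26 | CC(C)(C)[Si](C)(C)O[C@@H]1[C@H](OCOC)[C@@H](O[Si](C)(C)C(C)(C)C)/C(C)=C\[C@H](OC(O[Sm](I)I)=CC)C(=O)[C@@H](O[Si](C)(C)C(C)(C)C)[C@H]2[C@]4(C)OC(C)(C)O[C@@H]4C=C[C@]12C | intermediate
28 | trans-fused γ-lactone: 8-OH (as in the target), C17 H/CH3 epimers | CC(C)(C)[Si](C)(C)O[C@@H]1[C@H](OCOC)[C@@H](O[Si](C)(C)C(C)(C)C)/C(C)=C\[C@@H]2OC(=O)C(C)[C@@]2(O)[C@@H](O[Si](C)(C)C(C)(C)C)[C@H]2[C@]4(C)OC(C)(C)O[C@@H]4C=C[C@]12C | intermediate
29 | dilithium alkoxide/lactone enolate of 28 | CC(C)(C)[Si](C)(C)O[C@@H]1[C@H](OCOC)[C@@H](O[Si](C)(C)C(C)(C)C)/C(C)=C\[C@@H]2OC(O[Li])=C(C)[C@@]2(O[Li])[C@@H](O[Si](C)(C)C(C)(C)C)[C@H]2[C@]4(C)OC(C)(C)O[C@@H]4C=C[C@]12C | intermediate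
30 | 8,17-dihydroxy lactone (C7, C8, C17 as in the target), 2,4,9-tri-O-TBS, 3-O-MOM, 11,12-acetonide | CC(C)(C)[Si](C)(C)O[C@@H]1[C@H](OCOC)[C@@H](O[Si](C)(C)C(C)(C)C)/C(C)=C\[C@@H]2OC(=O)[C@@](C)(O)[C@@]2(O)[C@@H](O[Si](C)(C)C(C)(C)C)[C@H]2[C@]4(C)OC(C)(C)O[C@@H]4C=C[C@]12C | intermediate
31 | 2,4,9-triol (3-O-MOM, 11,12-acetonide) | O[C@@H]1[C@H](OCOC)[C@@H](O)/C(C)=C\[C@@H]2OC(=O)[C@@](C)(O)[C@@]2(O)[C@@H](O)[C@H]2[C@]4(C)OC(C)(C)O[C@@H]4C=C[C@]12C | intermediate
32 | 2,4,9-triacetate (3-O-MOM, 11,12-acetonide) | CC(=O)O[C@@H]1[C@H](OCOC)[C@@H](OC(C)=O)/C(C)=C\[C@@H]2OC(=O)[C@@](C)(O)[C@@]2(O)[C@@H](OC(C)=O)[C@H]2[C@]4(C)OC(C)(C)O[C@@H]4C=C[C@]12C | intermediate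
33 | target | CC(=O)O[C@@H]1[C@H](O)[C@@H](OC(C)=O)/C(C)=C\[C@@H]2OC(=O)[C@@](C)(O)[C@@]2(O)[C@@H](OC(C)=O)[C@H]2[C@](C)(O)[C@H](O)C=C[C@]12C | target

**Totals.** Total step count: 25. Longest linear sequence: 23 steps (steps 1–7 and 10–25, from 1); steps 8 and 9 make the side fragment 13.

**Steps most likely to fail**

Step 2. The cycloaddition may be too slow for the trisubstituted dienophile with the moderately electron-rich acetoxydiene, the diene may decompose under the strong Lewis acid, or facial discrimination may be poor. The fallback sets out from 3 and uses a more nucleophilic diene with a different chiral Lewis acid. (1E,3Z)-3-(tert-Butyldimethylsilyloxy)-N,N-dimethylpenta-1,3-dien-1-amine F1 (from 1-(dimethylamino)pent-1-en-3-one, KN(SiMe3)2, TBSCl) and 3 would be combined with the chiral complex (salen)CrSbF6 [salen = dianion of (R,R)-N,N′-bis(3,5-di-tert-butylsalicylidene)cyclohexane-1,2-diamine] to give the amino silyl enol ether cycloadduct F2 with the same C1–C14/C10–C11 connectivity. Dilute HCl work-up should give ethyl 6-formyl-2,6-dimethyl-3-oxocyclohex-4-ene-1-carboxylate F3. Kinetic enolisation toward C11 and triflation (KN(SiMe3)2, PhNTf2, −78 °C) should give the dienyl triflate F4, and reduction with Pd(OAc)2, PPh3, HCO2H and Bu3N comes back to the route at 5.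

Step 17. Transannular strain may favour oligomerisation over closure of the ten-membered ring, or the addition may show poor facial selectivity at C7. The fallback sets out from 22 and closes the ring at C5=C6 by metathesis instead. Vinylmagnesium bromide (THF, −78 °C, Felkin–Anh addition) should give the C7 vinyl carbinol F5. Hydrodeiodination (Bu3SnH, Pd(PPh3)4) should give the isopropenyl/vinyl diene F6. Ring-closing metathesis with the second-generation Grubbs catalyst at high dilution can only give the Z ring alkene and comes back to the route at 23.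

Step 22. The hydroxylation may occur on the wrong face of the enolate, or the dianion may open by retro-aldol cleavage. The fallback sets out from 23 and brings C17 in with its configuration fixed by a lactic acid acetal. Silylation (Et3SiOTf, 2,6-lutidine) should give the 7-O-TES ether F7, (NH4)2Ce(NO3)6 the C8 alcohol F8, and Dess–Martin oxidation the ketone F9. The lithium enolate of (2R,5R)-2-tert-butyl-5-methyl-1,3-dioxolan-4-one F10 (from (R)-lactic acid and pivalaldehyde) should add to F9 anti to its tert-butyl group to give the aldol adduct F11. Removal of the TES group with buffered fluoride should let the C7 hydroxyl open the dioxolanone with loss of pivalaldehyde, and this comes back to the route at 30.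

**Further compounds**

F1 | step 2 | (1E,3Z)-3-(tert-butyldimethylsilyloxy)-N,N-dimethylpenta-1,3-dien-1-amine | CN(C)/C=C/C(O[Si](C)(C)C(C)(C)C)=C/C
F2 | step 2 | ethyl 5-(dimethylamino)-6-formyl-2,6-dimethyl-3-(tert-butyldimethylsilyloxy)cyclohex-3-ene-1-carboxylate | O=C[C@@]1(C)C(N(C)C)C=C(O[Si](C)(C)C(C)(C)C)C(C)[C@@H]1C(=O)OCC
F3 | step 2 | ethyl 6-formyl-2,6-dimethyl-3-oxocyclohex-4-ene-1-carboxylate | O=C[C@@]1(C)C=CC(=O)C(C)[C@@H]1C(=O)OCC
F4 | step 2 | ethyl 6-formyl-2,6-dimethyl-3-(trifluoromethylsulfonyloxy)cyclohexa-2,4-diene-1-carboxylate | O=C[C@@]1(C)C=CC(OS(=O)(=O)C(F)(F)F)=C(C)[C@@H]1C(=O)OCC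
F5 | step 17 | C7 vinyl carbinol from 22 (7-OH anti to the 8-aryloxy group, Z-vinyl iodide retained) | CC(C)(C)[Si](C)(C)O[C@H]([C@H](OCOC)[C@@H](O[Si](C)(C)C(C)(C)C)/C(C)=C\I)[C@@]1(C)C=C[C@H]2OC(C)(C)O[C@@]2(C)[C@@H]1[C@H](O[Si](C)(C)C(C)(C)C)[C@@H](Oc3ccc(OC)cc3)[C@@H](O)C=C
F6 | step 17 | deiodinated diene (C5 isopropenyl, C7 vinyl carbinol) | CC(C)(C)[Si](C)(C)O[C@H]([C@H](OCOC)[C@@H](O[Si](C)(C)C(C)(C)C)C(C)=C)[C@@]1(C)C=C[C@H]2OC(C)(C)O[C@@]2(C)[C@@H]1[C@H](O[Si](C)(C)C(C)(C)C)[C@@H](Oc3ccc(OC)cc3)[C@@H](O)C=C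
F7 | step 22 | 7-O-triethylsilyl ether of 23 | CC(C)(C)[Si](C)(C)O[C@@H]1[C@H](OCOC)[C@@H](O[Si](C)(C)C(C)(C)C)/C(C)=C\[C@H](O[Si](CC)(CC)CC)[C@H](Oc3ccc(OC)cc3)[C@@H](O[Si](C)(C)C(C)(C)C)[C@H]2[C@]4(C)OC(C)(C)O[C@@H]4C=C[C@]12C
F8 | step 22 | C8 alcohol from F7 | CC(C)(C)[Si](C)(C)O[C@@H]1[C@H](OCOC)[C@@H](O[Si](C)(C)C(C)(C)C)/C(C)=C\[C@H](O[Si](CC)(CC)CC)[C@H](O)[C@@H](O[Si](C)(C)C(C)(C)C)[C@H]2[C@]4(C)OC(C)(C)O[C@@H]4C=C[C@]12C
F9 | step 22 | C8 ketone from F8 | CC(C)(C)[Si](C)(C)O[C@@H]1[C@H](OCOC)[C@@H](O[Si](C)(C)C(C)(C)C)/C(C)=C\[C@H](O[Si](CC)(CC)CC)C(=O)[C@@H](O[Si](C)(C)C(C)(C)C)[C@H]2[C@]4(C)OC(C)(C)O[C@@H]4C=C[C@]12C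
F10 | step 22 | (2R,5R)-2-tert-butyl-5-methyl-1,3-dioxolan-4-one | C[C@H]1O[C@@H](C(C)(C)C)OC1=O
F11 | step 22 | aldol adduct of F9 and the enolate of F10 (8-OH, C17 in the dioxolanone, methyl cis to tert-butyl) | CC(C)(C)[Si](C)(C)O[C@@H]1[C@H](OCOC)[C@@H](O[Si](C)(C)C(C)(C)C)/C(C)=C\[C@H](O[Si](CC)(CC)CC)[C@@](O)([C@]5(C)O[C@@H](C(C)(C)C)OC5=O)[C@@H](O[Si](C)(C)C(C)(C)C)[C@H]2[C@]4(C)OC(C)(C)O[C@@H]4C=C[C@]12C
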